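A curve fitted to rising readings can run on past what the charges pay for. So I drew up the bill before I chose the next step.

in all of them: D 0.20 M

| flask | X | remark | time |
|---|---|---|---|
| elm | 0.30 M | the very flask that is asked about, followed so far |  |
| flask | 0.300 M |  | 2.5 d |

elm run (percent of the D charged): time / h: Z / % = 0.333: 1; 1.00: 4; 1.50: 10; 2.50: 17; 4.00: 22; 5.00: 28

(scatter of a reading: 2 percentage points)

- time up to 2.5 d at which Z stands highest
- the amount of Z, in percent of the D charged, at that time

- a species is counted by the D in it: one L counts as two
- amounts and yields of Z count L too
- the earlier runs were read with a standard deviation of 2 percentage points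
- on the list of suspects stand: D + X -> G + J; X + G -> Z + J; D + Z <-> L; Z <-> Q; D <-> E
- in an amount of Z, one L counts as one Z

D to G takes one X and G to Z takes another, so each Z costs two X. I call the X needed to take every D to Z, as a share of the X charged, the X bill:

X bill = two × 0.20 M / 0.300 M = 133%

The bill exceeds the charge, so in this flask X is the limiting reagent. I then solved the far end. Suppose every D has taken one X and the remaining X has gone on to G:

Z = (0.300 M − 0.20 M) / 0.20 M = 50.0%

This sum supposes that G takes no X until D is gone, and it leaves out Q and E, so I held it as a mark and not as a ceiling. The last reading of this flask, 28% at 5.00 h, lay 22 percentage points below that mark, more than the scatter of 2 points. My decision was to leave both charges as they were and keep sampling towards 2.5 d.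

The forecast gave 50% at 1.5 d, expecting “a broad maximum near 50% somewhere after a day”. Its own sum differed from my mark: “the cap is about 60%”.

    D + X → G + J (k = 2.41 L mol⁻¹ h⁻¹)
    X + G → Z + J (k = 0.910 L mol⁻¹ h⁻¹)
    D + Z ⇌ L, settled at all times (K = 14.0 L mol⁻¹)
    Z ⇌ Q (K = 0.614, k = 0.0116 h⁻¹)
    D ⇌ E (K = 3.60, k = 0.0185 h⁻¹)

Z stood highest at 1.10 d, at 47.4%, earlier than the forecast's time. At that moment this flask held 8.19% of Q. With its bill of 133%, this flask had 0.39% of its X left at 2.50 d. The neighbour flask with 0.080 M of D has a bill of 53.3%, below its charge, so 46.7% of its X should stay over. That neighbour flask kept 48.0% of its X at 2.50 d.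

The numbers in the tables stem from a simulated flask for substances that don't exist; the scatter is artificial.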